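**Conventions (one line):** abietane numbering with α/β notation (β = face of the C10 methyl) is used for the tricyclic compounds; after ring contraction ring B is C5–C6–C8–C9–C10 with C7 exocyclic on C6; the SMILES strings are authoritative.
**Assumption (one line):** the 90–95% ee expected from step 9 is raised to >99% by recrystallising ketone 22.

## Retrosynthetic overview

1. Target ⇐ its 12-O-methyl ether 38 ⇐ Diels–Alder addition of myrcene to the α face of C8=C9 of methoxyquinone aldehyde 36 (ring D, formed last).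
2. 36 ⇐ Teuber oxidation of a 14-phenol ⇐ 6-5-6 ester 32 ⇐ Wolff ring contraction of the 6-diazo-7-oxo-abietatriene 29 (ring B contracted).
3. Abietatriene 24 ⇐ enone 20 by reductive methylation (C5 and gem-dimethyl) and Wolff–Kishner reduction; 20 ⇐ diketone 18 by aldol condensation (ring A).
4. Key C10–C1 bond: intermolecular asymmetric Michael addition of the (R)-1-phenylethylamine enamine of 1-methyl-2-tetralone 13 to ethyl vinyl ketone; it sets C10, which controls C5, C6, C8 and C9.
5. 13 ⇐ Haworth tetralone synthesis from 1,3-dimethoxybenzene, acetone and succinic anhydride. Ring order: C (arene) → B → A → B contracted → C to quinone → D.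

## Route

Step 1
Reactants: 1 1,3-dimethoxybenzene; 2 acetone
Product: 4 2-(2,6-dimethoxyphenyl)propan-2-ol, via 2,6-dimethoxyphenyllithium 3 (not isolated)
Conditions: n-BuLi (1.1 equiv), THF, 0 °C → rt, 2 h; acetone, −78 °C → rt; H2O quench
Reagents that add atoms: none
Why: Directed ortho-metalation occurs only at C2 between the two methoxy groups, and the aryllithium adds to acetone (carbonyl addition).

Step 2
Reactants: 4 2-(2,6-dimethoxyphenyl)propan-2-ol
Product: 5 2-isopropyl-1,3-dimethoxybenzene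
Conditions: Et3SiH (1.5 equiv), CF3CO2H, CH2Cl2, 0 °C → rt
Reagents that add atoms: none
Why: Ionic hydrogenation, in which the tertiary benzylic cation formed in acid is trapped by silane hydride.

Step 3
Reactants: 5 2-isopropyl-1,3-dimethoxybenzene; 6 succinic anhydride
Product: 7 4-(3-isopropyl-2,4-dimethoxyphenyl)-4-oxobutanoic acid
Conditions: AlCl3 (2.2 equiv), CH2Cl2/MeNO2, 0 °C → rt; aq. HCl work-up
Reagents that add atoms: none
Why: Friedel–Crafts acylation (first Haworth step) at C4, the only position ortho/para to both methoxy groups.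

Step 4
Reactants: 7 4-(3-isopropyl-2,4-dimethoxyphenyl)-4-oxobutanoic acid
Product: 8 4-(3-isopropyl-2,4-dimethoxyphenyl)butanoic acid
Conditions: H2 (4 atm), Pd/C (10%), AcOH, cat. HClO4, 60 °C
Reagents that add atoms: none
Why: Acid-assisted catalytic hydrogenolysis of an electron-rich aryl ketone to the methylene.

Step 5
Reactants: 8 4-(3-isopropyl-2,4-dimethoxyphenyl)butanoic acid
Product: 9 6-isopropyl-5,7-dimethoxy-3,4-dihydronaphthalen-1(2H)-one
Conditions: polyphosphoric acid, 80 °C, 1 h
Reagents that add atoms: none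
Why: Intramolecular Friedel–Crafts acylation at the only free position ortho to the chain (para to the isopropyl group).

Step 6
Reactants: 9 6-isopropyl-5,7-dimethoxy-3,4-dihydronaphthalen-1(2H)-one
Product: 11 7-isopropyl-6,8-dimethoxy-4-methyl-1,2-dihydronaphthalene, via tertiary alcohol 10 (not isolated)
Conditions: MeMgBr (1.5 equiv), THF, 0 °C → rt; H2O quench; then TsOH·H2O (5 mol%), toluene, 80 °C
Reagents that add atoms: methylmagnesium bromide C[Mg]Br
Why: Grignard addition followed by E1 dehydration of the tertiary benzylic alcohol to the conjugated endocyclic alkene.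

Step 7
Reactants: 11 7-isopropyl-6,8-dimethoxy-4-methyl-1,2-dihydronaphthalene
Product: 13 6-isopropyl-5,7-dimethoxy-1-methyl-3,4-dihydronaphthalen-2(1H)-one (racemic), via epoxide 12 (not isolated)
Conditions: mCPBA (1.1 equiv), CH2Cl2/0.5 M aq. NaHCO3, 0 °C; then TsOH·H2O (5 mol%), toluene, rt → 60 °C, N2
Reagents that add atoms: mCPBA (3-chloroperoxybenzoic acid) OOC(=O)c1cccc(Cl)c1
Why: Prilezhaev epoxidation then Meinwald rearrangement, in which the epoxide opens to the tertiary benzylic cation and a 1,2-hydride shift gives the 2-tetralone; the C1 centre is later made planar in the enamine, so the racemate suffices.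

Step 8
Reactants: 13 6-isopropyl-5,7-dimethoxy-1-methyl-3,4-dihydronaphthalen-2(1H)-one; 14 (R)-1-phenylethylamine
Product: 15 6-isopropyl-5,7-dimethoxy-1-methyl-N-[(1R)-1-phenylethyl]-3,4-dihydronaphthalen-2-amine (secondary enamine; imine tautomer in equilibrium; used crude)
Conditions: TsOH·H2O (1 mol%), toluene, Dean–Stark, reflux, N2
Reagents that add atoms: none
Why: Imine condensation with azeotropic water removal, the arene-conjugated C1=C2 enamine tautomer being favoured.

Step 9
Reactants: 15 the (R)-1-phenylethyl enamine; 16 ethyl vinyl ketone (pent-1-en-3-one)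
Product: 18 (1R)-6-isopropyl-5,7-dimethoxy-1-methyl-1-(3-oxopentyl)-3,4-dihydronaphthalen-2(1H)-one, via Michael adduct imine 17 (not isolated)
Conditions: ethyl vinyl ketone (1.3 equiv), THF, 35 °C, 3–5 d; then 10% aq. AcOH, rt, 2 h
Reagents that add atoms: water O
Why: Asymmetric Michael addition of a chiral secondary enamine (deracemising alkylation through a compact aza-ene-like chair transition state with internal N–H transfer), in which the enone is attacked on the enamine face anti to the phenyl group of the (R)-auxiliary to create the quaternary C10 centre as (R)-18 (natural 10β-methyl series) before hydrolysis releases the amine.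

Step 10
Reactants: 18 the (1R)-1,5-diketone
Product: 20 (4aS)-7-isopropyl-6,8-dimethoxy-1,4a-dimethyl-4,4a,9,10-tetrahydrophenanthren-2(3H)-one, via aldol ketol 19 (not isolated)
Conditions: NaOMe (0.3 equiv), MeOH, 60 °C
Reagents that add atoms: none
Why: Intramolecular aldol condensation (second half of a Robinson annulation) closes ring A to the conjugated enone without touching the quaternary centre.

Step 11
Reactants: 20 the tricyclic enone
Product: 22 12,14-dimethoxyabieta-8,11,13-trien-3-one (5α-H; 10β-methyl), via lithium enolate 21 (not isolated)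
Conditions: Li (2.2 equiv), NH3(l)/THF, t-BuOH (1.0 equiv), −78 °C; then MeI (5 equiv), −78 → −33 °C; H2O work-up
Reagents that add atoms: iodomethane CI
Why: Dissolving-metal enone reduction with Stork reductive alkylation, in which C5 is protonated axially anti to the C10 methyl to give the trans A/B fusion and the regiodefined C3 enolate is C-methylated at C4 to complete the gem-dimethyl group.

Step 12
Reactants: 22 12,14-dimethoxyabieta-8,11,13-trien-3-one
Product: 24 12,14-dimethoxyabieta-8,11,13-triene, via hydrazone 23 (not isolated)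
Conditions: N2H4·H2O, KOH, diethylene glycol, 130 °C then 200 °C
Reagents that add atoms: none
Why: Wolff–Kishner reduction (Huang-Minlon procedure), standard for hindered 3-oxo-4,4-dimethyl terpenoids and without effect on the non-enolisable stereocentres.

Step 13
Reactants: 24 12,14-dimethoxyabieta-8,11,13-triene
Product: 25 12,14-dimethoxyabieta-8,11,13-trien-7-one
Conditions: Rh2(cap)4 (dirhodium tetrakis(caprolactamate), 1 mol%), t-BuOOH (70% aq., 5 equiv), NaHCO3 (0.5 equiv), ClCH2CH2Cl, 40 °C
Reagents that add atoms: tert-butyl hydroperoxide CC(C)(C)OO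
Why: Radical benzylic C–H oxidation at C7, the only benzylic methylene (the isopropyl methine is twisted out of conjugation by its two ortho methoxy groups).

Step 14
Reactants: 25 12,14-dimethoxyabieta-8,11,13-trien-7-one
Product: 26 14-hydroxy-12-methoxyabieta-8,11,13-trien-7-one
Conditions: BCl3 (1.5 equiv), CH2Cl2, −78 → 0 °C; H2O
Reagents that add atoms: none
Why: Chelation-controlled Lewis-acid ether cleavage, in which only the methoxy group peri to the C7 carbonyl forms the six-membered boron chelate and is demethylated.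

Step 15
Reactants: 26 14-hydroxy-12-methoxyabieta-8,11,13-trien-7-one
Product: 27 14-benzyloxy-12-methoxyabieta-8,11,13-trien-7-one
Conditions: BnBr (1.3 equiv), K2CO3 (2 equiv), DMF, 60 °C
Reagents that add atoms: benzyl bromide BrCc1ccccc1
Why: Williamson etherification of the phenol, giving an O14 group orthogonal to the 12-OMe and stable to the base, light and hydride of the next steps.

Step 16
Reactants: 27 14-benzyloxy-12-methoxyabieta-8,11,13-trien-7-one
Product: 29 14-benzyloxy-6-diazo-12-methoxyabieta-8,11,13-trien-7-one, via trifluoroacetyl ketone 28 (not isolated)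
Conditions: LiN(SiMe3)2 (1.1 equiv), THF, −78 °C; CF3CO2CH2CF3 (1.3 equiv); dilute HCl work-up; then MsN3 (1.5 equiv), Et3N, H2O (1 equiv), MeCN, rt
Reagents that add atoms: methanesulfonyl azide CS(=O)(=O)N=[N+]=[N-]
Why: Detrifluoroacetylative (Regitz-type) diazo transfer, with C6 the only enolisable position of the aryl ketone and C5 untouched.

Step 17
Reactants: 29 14-benzyloxy-6-diazo-12-methoxyabieta-8,11,13-trien-7-one
Product: 32 methyl 14-benzyloxy-12-methoxy-8(7→6)abeo-abieta-8,11,13-trien-7-oate (6α-CO2Me; 5α-H; 10β-methyl), via ketene 30 (not isolated), via ester epimer mixture 31 (not isolated)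
Conditions: hν (365 nm), MeOH/THF, rt; then NaOMe (0.5 equiv), 50 °C
Reagents that add atoms: methanol CO
Why: Photochemical Wolff rearrangement, in which the aryl carbon C8 shifts from C7 to C6 with loss of N2 to give the ring-contracted ketene trapped by MeOH, and NaOMe then equilibrates C6 to the more stable 6α ester (anti to the C10 methyl and clear of the C4 gem-dimethyl group).

Step 18
Reactants: 32 the 6α methyl ester
Product: 33 14-benzyloxy-12-methoxy-8(7→6)abeo-abieta-8,11,13-trien-7-ol (6α-CH2OH)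
Conditions: LiAlH4 (1.5 equiv), THF, 0 °C → rt; H2O work-up
Reagents that add atoms: none
Why: Hydride reduction of the ester to the primary alcohol, removing the acidity at C6 so its configuration is held.

Step 19
Reactants: 33 the benzyl ether alcohol
Product: 34 12-methoxy-8(7→6)abeo-abieta-8,11,13-triene-7,14-diol (6α-CH2OH; free 14-phenol)
Conditions: H2 (1 atm), Pd/C (10%), EtOAc/EtOH, rt
Reagents that add atoms: none
Why: Hydrogenolysis of the aryl benzyl ether in a molecule with no other reducible group.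

Step 20
Reactants: 34 the 14-phenol
Product: 35 7-hydroxy-12-methoxy-8(7→6)abeo-abieta-8,12-diene-11,14-dione (methoxy-p-quinone; 6α-CH2OH)
Conditions: (KO3S)2NO (potassium nitrosodisulfonate, 2.5 equiv), KH2PO4 buffer, acetone/H2O, rt
Reagents that add atoms: potassium nitrosodisulfonate [K+].[K+].[O-]S(=O)(=O)N([O])S(=O)(=O)[O-]
Why: Teuber oxidation, in which the phenoxyl radical is oxygenated at the free para position C11 to give the 11,14-quinone with the 12-OMe retained.

Step 21
Reactants: 35 the quinone alcohol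
Product: 36 12-methoxy-11,14-dioxo-8(7→6)abeo-abieta-8,12-dien-7-al (6α-CHO)
Conditions: Dess–Martin periodinane (1.3 equiv), CH2Cl2, 0 °C → rt
Reagents that add atoms: none
Why: Dess–Martin oxidation of the primary alcohol to the aldehyde under neutral conditions that tolerate the methoxyquinone, 6α being the thermodynamic configuration.

Step 22
Reactants: 36 the methoxyquinone aldehyde; 37 myrcene (7-methyl-3-methyleneocta-1,6-diene)
Product: 38 12-O-methyl ether of the target (cis-8α,9α-fused cyclohexene carrying the 4-methylpent-3-enyl group on the alkene carbon joined through CH2 to C9)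
Conditions: Er(fod)3 [tris(6,6,7,7,8,8,8-heptafluoro-2,2-dimethyloctane-3,5-dionato)erbium, 0.5 equiv], myrcene (5 equiv), CH2Cl2, 30 °C, dark, 48 h
Reagents that add atoms: none
Why: Lewis-acid-promoted Diels–Alder reaction, in which erbium on the more basic vinylogous-ester carbonyl C14=O (two-point binding with the adjacent aldehyde) makes C9 the electrophilic terminus for the nucleophilic CH2 next to the substituted diene carbon ("para" rule), and suprafacial addition to the α face, anti to the C10 methyl, sets C8 and C9 cis.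

Step 23
Reactants: 38 the 12-O-methyl adduct
Product: 39 target CNP0239256.1
Conditions: LiOH (3 equiv), THF/H2O (3:1), 0 °C → rt; then 1 M HCl to pH 3 at 0 °C
Reagents that add atoms: lithium hydroxide [Li+].[OH-]
Why: Addition–elimination hydrolysis of the vinylogous methyl ester at C12, under base to avoid acid-induced Prins/carbonyl-ene closure of the aldehyde onto the ring D alkene; C8 and C9 are quaternary and 6α-CHO is the stable epimer, so no centre is at risk.

## Compound list

1 | 1,3-dimethoxybenzene | COc1cccc(OC)c1 | starting material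
2 | acetone | CC(C)=O | starting material
3 | 2,6-dimethoxyphenyllithium | [Li]c1c(OC)cccc1OC | intermediate
4 | 2-(2,6-dimethoxyphenyl)propan-2-ol | COc1cccc(OC)c1C(C)(C)O | intermediate
5 | 2-isopropyl-1,3-dimethoxybenzene | COc1cccc(OC)c1C(C)C | intermediate
6 | succinic anhydride | O=C1CCC(=O)O1 | starting material
7 | 4-(3-isopropyl-2,4-dimethoxyphenyl)-4-oxobutanoic acid | COc1ccc(C(=O)CCC(=O)O)c(OC)c1C(C)C | intermediate
8 | 4-(3-isopropyl-2,4-dimethoxyphenyl)butanoic acid | COc1ccc(CCCC(=O)O)c(OC)c1C(C)C | intermediate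
9 | 6-isopropyl-5,7-dimethoxy-3,4-dihydronaphthalen-1(2H)-one | COc1cc2C(=O)CCCc2c(OC)c1C(C)C | intermediate
10 | 6-isopropyl-5,7-dimethoxy-1-methyl-1,2,3,4-tetrahydronaphthalen-1-ol (racemic) | COc1cc2c(CCCC2(C)O)c(OC)c1C(C)C | intermediate
11 | 7-isopropyl-6,8-dimethoxy-4-methyl-1,2-dihydronaphthalene | COc1cc2C(C)=CCCc2c(OC)c1C(C)C | intermediate
12 | 3,4-epoxide of 11 (racemic) | COc1cc2c(CCC3OC23C)c(OC)c1C(C)C | intermediate
13 | 6-isopropyl-5,7-dimethoxy-1-methyl-3,4-dihydronaphthalen-2(1H)-one (racemic) | COc1cc2C(C)C(=O)CCc2c(OC)c1C(C)C | intermediate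
14 | (R)-1-phenylethylamine | C[C@@H](N)c1ccccc1 | starting material
15 | 6-isopropyl-5,7-dimethoxy-1-methyl-N-[(1R)-1-phenylethyl]-3,4-dihydronaphthalen-2-amine (enamine tautomer) | COc1cc2C(C)=C(N[C@H](C)c3ccccc3)CCc2c(OC)c1C(C)C | intermediate
16 | ethyl vinyl ketone (pent-1-en-3-one) | CCC(=O)C=C | starting material
17 | N-[(1R)-1-phenylethyl] imine of 18 | COc1cc2c(c(OC)c1C(C)C)CCC(=N[C@H](C)c3ccccc3)[C@]2(C)CCC(=O)CC | intermediate
18 | (1R)-6-isopropyl-5,7-dimethoxy-1-methyl-1-(3-oxopentyl)-3,4-dihydronaphthalen-2(1H)-one | COc1cc2c(c(OC)c1C(C)C)CCC(=O)[C@]2(C)CCC(=O)CC | intermediate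
19 | aldol ketol (5-hydroxy-4-methyl-3-ketone, mixture at C4 and C5, 10β-methyl) | COc1cc2[C@@]3(C)CCC(=O)C(C)C3(O)CCc2c(OC)c1C(C)C | intermediate
20 | (4aS)-7-isopropyl-6,8-dimethoxy-1,4a-dimethyl-4,4a,9,10-tetrahydrophenanthren-2(3H)-one | COc1cc2[C@@]3(C)CCC(=O)C(C)=C3CCc2c(OC)c1C(C)C | intermediate
21 | lithium C3-enolate of the 5α-H dihydro compound | COc1cc2[C@@]3(C)CCC(O[Li])=C(C)[C@@H]3CCc2c(OC)c1C(C)C | intermediate
22 | 12,14-dimethoxyabieta-8,11,13-trien-3-one (5α-H, 10β-Me) | COc1cc2[C@@]3(C)CCC(=O)C(C)(C)[C@@H]3CCc2c(OC)c1C(C)C | intermediate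
23 | hydrazone of 22 | COc1cc2[C@@]3(C)CCC(=NN)C(C)(C)[C@@H]3CCc2c(OC)c1C(C)C | intermediate
24 | 12,14-dimethoxyabieta-8,11,13-triene | COc1cc2[C@@]3(C)CCCC(C)(C)[C@@H]3CCc2c(OC)c1C(C)C | intermediate
25 | 12,14-dimethoxyabieta-8,11,13-trien-7-one | COc1cc2[C@@]3(C)CCCC(C)(C)[C@@H]3CC(=O)c2c(OC)c1C(C)C | intermediate
26 | 14-hydroxy-12-methoxyabieta-8,11,13-trien-7-one | COc1cc2[C@@]3(C)CCCC(C)(C)[C@@H]3CC(=O)c2c(O)c1C(C)C | intermediate
27 | 14-benzyloxy-12-methoxyabieta-8,11,13-trien-7-one | COc1cc2[C@@]3(C)CCCC(C)(C)[C@@H]3CC(=O)c2c(OCc4ccccc4)c1C(C)C | intermediate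
28 | 14-benzyloxy-12-methoxy-6-(trifluoroacetyl)abieta-8,11,13-trien-7-one (C6 mixture/enol) | COc1cc2[C@@]3(C)CCCC(C)(C)[C@@H]3C(C(=O)C(F)(F)F)C(=O)c2c(OCc4ccccc4)c1C(C)C | intermediate
29 | 14-benzyloxy-6-diazo-12-methoxyabieta-8,11,13-trien-7-one | COc1cc2[C@@]3(C)CCCC(C)(C)[C@@H]3C(=[N+]=[N-])C(=O)c2c(OCc4ccccc4)c1C(C)C | intermediate
30 | ring-contracted ketene (C6=C7=O) | COc1cc2[C@@]3(C)CCCC(C)(C)[C@@H]3C(=C=O)c2c(OCc4ccccc4)c1C(C)C | intermediate
31 | ring-contracted methyl ester, C6 epimer mixture | COc1cc2[C@@]3(C)CCCC(C)(C)[C@@H]3C(C(=O)OC)c2c(OCc4ccccc4)c1C(C)C | intermediate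
32 | methyl 14-benzyloxy-12-methoxy-8(7→6)abeo-abieta-8,11,13-trien-7-oate (6α-CO2Me, 5α-H, 10β-Me) | COc1cc2[C@@]3(C)CCCC(C)(C)[C@@H]3[C@@H](C(=O)OC)c2c(OCc4ccccc4)c1C(C)C | intermediate
33 | 14-benzyloxy-12-methoxy-8(7→6)abeo-abieta-8,11,13-trien-7-ol (6α-CH2OH) | COc1cc2[C@@]3(C)CCCC(C)(C)[C@@H]3[C@@H](CO)c2c(OCc4ccccc4)c1C(C)C | intermediate
34 | 12-methoxy-8(7→6)abeo-abieta-8,11,13-triene-7,14-diol | COc1cc2[C@@]3(C)CCCC(C)(C)[C@@H]3[C@@H](CO)c2c(O)c1C(C)C | intermediate
35 | 7-hydroxy-12-methoxy-8(7→6)abeo-abieta-8,12-diene-11,14-dione | COC1=C(C(C)C)C(=O)C2=C(C1=O)[C@@]1(C)CCCC(C)(C)[C@@H]1[C@H]2CO | intermediate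
36 | 12-methoxy-11,14-dioxo-8(7→6)abeo-abieta-8,12-dien-7-al (6α-CHO) | COC1=C(C(C)C)C(=O)C2=C(C1=O)[C@@]1(C)CCCC(C)(C)[C@@H]1[C@H]2C=O | intermediate
37 | myrcene | CC(C)=CCCC(=C)C=C | starting material
38 | 12-O-methyl ether of the target | CC(C)=CCCC1=CC[C@@]23C(=O)C(C(C)C)=C(OC)C(=O)[C@]2(C1)[C@@]1(C)CCCC(C)(C)[C@@H]1[C@H]3C=O | intermediate
39 | CNP0239256.1 | CC(C)=CCCC1=CC[C@@]23C(=O)C(C(C)C)=C(O)C(=O)[C@]2(C1)[C@@]1(C)CCCC(C)(C)[C@@H]1[C@H]3C=O | target

## Step count and risks

Total steps: 23. Longest linear sequence: 23 steps (from 1,3-dimethoxybenzene; compounds 2, 6, 14, 16 and 37 are bought).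

**Step 22 (Diels–Alder) is the most likely to fail.** The concerns are the regiochemistry on a hindered tetrasubstituted quinone bond and Prins/carbonyl-ene closure of the free aldehyde onto the new ring D alkene. The fallback runs the cycloaddition before the aldehyde exists and uses a strictly monodentate boron Lewis acid. It sets out from 35: Ac2O/pyridine gives 7-acetoxy-12-methoxy-8(7→6)abeo-abieta-8,12-diene-11,14-dione F7. BF3·OEt2 (1.2 equiv) with myrcene in CH2Cl2 at −78 → −20 °C binds only the vinylogous-ester carbonyl C14=O and gives the adduct acetate F8. K2CO3/MeOH removes the acetate to give the adduct alcohol F9. Dess–Martin oxidation then returns to the route at 38.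

**Step 16 (diazo transfer to the hindered peri-alkoxy ketone, and with it the Wolff step 17).** The fallback contracts the ring by an oxidative 1,2-aryl shift instead. It sets out from 27: NaBH4/MeOH gives 14-benzyloxy-12-methoxyabieta-8,11,13-trien-7-ol F3. TsOH in toluene at 80 °C dehydrates it to 14-benzyloxy-12-methoxyabieta-6,8,11,13-tetraene F4. PhI(OH)OTs in MeOH/HC(OMe)3 at 0 °C adds at C6, methanol adds at C7, and C8 migrates to C6 with loss of iodobenzene to give the ring-contracted 7,7-dimethyl acetal F5. Aqueous TsOH/acetone and brief K2CO3/MeOH equilibration give the 6α aldehyde 14-benzyloxy-12-methoxy-8(7→6)abeo-abieta-8,11,13-trien-7-al F6. NaBH4 reduction comes back to the route at 33.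

**Step 13 (benzylic oxidation next to a very electron-rich arene).** Ring oxidation or attack at the isopropyl methine may compete. The fallback replaces direct C–H oxygenation by hydride abstraction, solvolysis and alcohol oxidation. It sets out from 24: DDQ (1.2 equiv) in AcOH at rt removes the C7 hydride (cation stabilised by the ortho 14-OMe) and acetate capture gives 7-acetoxy-12,14-dimethoxyabieta-8,11,13-triene F1. K2CO3/MeOH gives 12,14-dimethoxyabieta-8,11,13-trien-7-ol F2. MnO2 in CH2Cl2 oxidises the benzylic alcohol and comes back to the route at 25.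

## Further compounds

F1 | step 13 | 7-acetoxy-12,14-dimethoxyabieta-8,11,13-triene (C7 epimers) | COc1cc2[C@@]3(C)CCCC(C)(C)[C@@H]3CC(OC(C)=O)c2c(OC)c1C(C)C
F2 | step 13 | 12,14-dimethoxyabieta-8,11,13-trien-7-ol (C7 epimers) | COc1cc2[C@@]3(C)CCCC(C)(C)[C@@H]3CC(O)c2c(OC)c1C(C)C
F3 | step 16 | 14-benzyloxy-12-methoxyabieta-8,11,13-trien-7-ol (C7 epimers) | COc1cc2[C@@]3(C)CCCC(C)(C)[C@@H]3CC(O)c2c(OCc4ccccc4)c1C(C)C
F4 | step 16 | 14-benzyloxy-12-methoxyabieta-6,8,11,13-tetraene | COc1cc2[C@@]3(C)CCCC(C)(C)[C@@H]3C=Cc2c(OCc4ccccc4)c1C(C)C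
F5 | step 16 | 14-benzyloxy-7,7,12-trimethoxy-8(7→6)abeo-abieta-8,11,13-triene (dimethyl acetal, C6 epimers) | COc1cc2[C@@]3(C)CCCC(C)(C)[C@@H]3C(C(OC)OC)c2c(OCc4ccccc4)c1C(C)C
F6 | step 16 | 14-benzyloxy-12-methoxy-8(7→6)abeo-abieta-8,11,13-trien-7-al (6α-CHO) | COc1cc2[C@@]3(C)CCCC(C)(C)[C@@H]3[C@@H](C=O)c2c(OCc4ccccc4)c1C(C)C
F7 | step 22 | 7-acetoxy-12-methoxy-8(7→6)abeo-abieta-8,12-diene-11,14-dione | COC1=C(C(C)C)C(=O)C2=C(C1=O)[C@@]1(C)CCCC(C)(C)[C@@H]1[C@H]2COC(C)=O
F8 | step 22 | myrcene adduct of F7 (12-OMe, 6α-CH2OAc) | CC(C)=CCCC1=CC[C@@]23C(=O)C(C(C)C)=C(OC)C(=O)[C@]2(C1)[C@@]1(C)CCCC(C)(C)[C@@H]1[C@H]3COC(C)=O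
F9 | step 22 | adduct alcohol (12-OMe, 6α-CH2OH) | CC(C)=CCCC1=CC[C@@]23C(=O)C(C(C)C)=C(OC)C(=O)[C@]2(C1)[C@@]1(C)CCCC(C)(C)[C@@H]1[C@H]3CO
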